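The earlier runs and the new flask are calculated from invented constants, noise included.

in all of them: solid substrate 10 mM
- delta: coupling partner 60 mM; run made earlier
- flask: coupling partner 30.0 mM; time 2.5 min
delta run (percent of the solid substrate charged)

| time / s | triple product / % | tetra adduct / % |
|---|---|---|
| 10.0 | 0 | 0 |
| 15.0 | 0.3 | 0 |
| 30.0 | 2.3 | 0.7 |
| 50.0 | 8.1 | 4.6 |

(readings scatter by 0.3 percentage points)
- solid, in amounts per volume of the solution: solid substrate
- at the start none of the solid substrate is in solution
1. equivalents of coupling partner to solid substrate, everything else as given, that leave most triple product at 2.5 min
2. the amount of triple product then, in percent of the solid substrate charged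
3. the amount of triple product with the amounts as given

1. A ratio of 0.568, tetra adduct to triple product at 50.0 s, up from 0.304 at 30.0 s, was where I started. I assumed a chain of equal additions of coupling partner, 3 in triple product and 4 in tetra adduct. That ratio is then a quarter of the mean number of additions, so its climb reads as 0.0527 s⁻¹ at 60 mM.

2. In such a chain, triple product is the cube of the count over 6, times the exponential of minus the count. The delta run's last triple reading gave a count of 0.786 at first and 1.14 after iteration. At that pace, neglecting the fall of partner, the solid cost a lag of 28.4 s.

3. Each addition spends one partner, so the pace falls with the partner left, and the integral is closed: count = equivalents × (1 − exp(−0.00879 s⁻¹ × (time − lag))).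

4. The flask has half the partner of the delta run but runs to 2.5 min. I got 1.97 for this addition count, the mean partners taken up per solid substrate charged. It ends above the delta run's last reading because its count is larger, at 17.8% triple product by my reckoning. A count of 3 gives the peak, 22.4%, at 4.57 equivalents.

5. The forecast parts from my figures by more than the scatter of a reading: it gave 14% against my 17.8%, and 20% at 5.5 equiv against my 22.4% at 4.57 equivalents, though on the same rule that “Triple peaks at about three additions on average”.

6. The flask gives 15.0%, with 20.8% at 4.92 equiv.

    coupling partner + double product → triple product (k = 0.780 M⁻¹ s⁻¹)
    coupling partner + mono adduct → double product (k = 0.610 M⁻¹ s⁻¹)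
    solid substrate ⇌ starting material, rate k3*(cs3 - [starting material]) while solid is left; crystals form when [starting material] > cs3 (solubility = 7.00 mM, k = 0.0560 s⁻¹)
    coupling partner + triple product → tetra adduct (k = 0.720 M⁻¹ s⁻¹)
    starting material + coupling partner → mono adduct (k = 0.700 M⁻¹ s⁻¹)

Partner bound in the flask came to 1.69 equiv per solid substrate charged, below my count of 1.97. Put into the chain formula, the count from the partner left in the flask gives 14.8% triple product.

7. For the neighbour charged with 12 mM of partner, the count is 0.788, which gives 3.71% triple product. The computed flask holds 2.89%, with 0.666 equivalents of partner taken up.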